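**Strategy.** The target is cut at the C4–C6 interflavan bond into a flavan-4-yl cation precursor and a nucleophilic all-cis flavan-3,4-diol unit. The pyran ring of the diol unit (O1, C2, C3, C4, C4a, C8a) is made from a 1-arylindane: a Hock rearrangement of a tertiary benzylic hydroperoxide inserts O1 between the electron-rich aryl carbon C8a (ortho to C8–O) and the aryl-bearing C2, and silane reduction of the resulting 2-aryl oxocarbenium ion sets C2 cis to the C3/C4 oxygens. The precursor is a 3-aryl-indane-1,2,3-triol whose cis-1,2-diol is locked as a cyclic carbonate, made from a 3-arylindenone by CBS reduction and directed epoxidation.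

Key step: step 7

Remark: flavan numbering (O1, C2–C4, C4a–C8a) is used for both halves; "diol unit" is the flavan-3,4-diol half and "upper unit" the 4-aryl-flavan-3-ol half. Indane intermediates are numbered with C1 = CH–O and C3 = the aryl-bearing carbon. Compounds 1, 2, 4, 14 and 17 are assumed to be purchasable.

Step 1
Reactants: 1 2,3-bis(benzyloxy)benzaldehyde; 2 tert-butyl (triphenylphosphoranylidene)acetate
Product: 3 tert-butyl (E)-3-[2,3-bis(benzyloxy)phenyl]prop-2-enoate
Conditions: toluene, 80 °C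
Reagents that add atoms: none
Why: Wittig olefination with a stabilised ylide should give the (E)-acrylate.

Step 2
Reactants: 3 tert-butyl (E)-3-[2,3-bis(benzyloxy)phenyl]prop-2-enoate; 4 4-iodophenyl acetate
Product: 5 tert-butyl (Z)-3-(4-acetoxyphenyl)-3-[2,3-bis(benzyloxy)phenyl]prop-2-enoate
Conditions: Pd(OAc)2 (5 mol %), P(o-tol)3, Et3N, DMF, 110 °C
Reagents that add atoms: none
Why: Heck arylation (syn carbopalladation, then syn β-hydride elimination) should place the new aryl group trans to the ester, so the bis(benzyloxy)phenyl ring stays cis to the carboxyl group as the next ring closure requires.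

Step 3
Reactants: 5 tert-butyl (Z)-3-(4-acetoxyphenyl)-3-[2,3-bis(benzyloxy)phenyl]prop-2-enoate
Product: 6 4-[4,5-bis(benzyloxy)-1-oxo-1H-inden-3-yl]phenyl acetate
Conditions: CF3CO2H, (CF3CO)2O, CH2Cl2, 0 °C to rt
Reagents that add atoms: none
Why: Acidolysis of the tert-butyl ester and intramolecular Friedel–Crafts acylation through the mixed anhydride should close the five-membered enone ring at the position para to the 3-benzyloxy group, the acetoxyphenyl ring being much less nucleophilic.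

Step 4
Reactants: 6 4-[4,5-bis(benzyloxy)-1-oxo-1H-inden-3-yl]phenyl acetate
Product: 7 4-[(1S)-4,5-bis(benzyloxy)-1-hydroxy-1H-inden-3-yl]phenyl acetate
Conditions: (R)-2-methyl-CBS-oxazaborolidine (10 mol %), BH3·SMe2, THF, −20 °C
Reagents that add atoms: none
Why: Corey–Bakshi–Shibata 1,2-reduction with the fused arene as the large group should set C1 (the future C4 of the diol unit) as (S).

Step 5
Reactants: 7 4-[(1S)-4,5-bis(benzyloxy)-1-hydroxy-1H-inden-3-yl]phenyl acetate
Product: 9 4-[(1R,2R)-4,5-bis(benzyloxy)-1,2,3-trihydroxyindan-3-yl]phenyl acetate (1-OH and 2-OH cis; C3 epimers), via epoxy alcohol 8 (not isolated)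
Conditions: VO(acac)2 (cat.), t-BuOOH, CH2Cl2, 0 °C; then THF/H2O, cat. HClO4, 0 °C
Reagents that add atoms: tert-butyl hydroperoxide (CC(C)(C)OO); water (O)
Why: Hydroxyl-directed vanadium-catalysed epoxidation should deliver oxygen syn to the 1-OH, and SN1 hydrolysis at the diaryl-substituted C3 leaves the C2–O bond untouched, which fixes the cis-1,2-diol (future C3 and C4 of the diol unit).

Step 6
Reactants: 9 4-[(1R,2R)-4,5-bis(benzyloxy)-1,2,3-trihydroxyindan-3-yl]phenyl acetate
Product: 10 4-[(1R,2R)-4,5-bis(benzyloxy)-1,2-(carbonyldioxy)-3-hydroxyindan-3-yl]phenyl acetate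
Conditions: 1,1'-carbonyldiimidazole, THF, rt
Reagents that add atoms: 1,1'-carbonyldiimidazole (O=C(n1ccnc1)n1ccnc1)
Why: Cyclic carbonate formation should occur across the cis secondary 1,2-diol and leave the hindered tertiary alcohol free.

Step 7
Reactants: 10 4-[(1R,2R)-4,5-bis(benzyloxy)-1,2-(carbonyldioxy)-3-hydroxyindan-3-yl]phenyl acetate
Product: 13 4-[(2R,3S,4R)-7,8-bis(benzyloxy)-3,4-(carbonyldioxy)chroman-2-yl]phenyl acetate (2,3-cis-3,4-cis), via hydroperoxide 11 (not isolated), via oxocarbenium ion 12 (not isolated)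
Conditions: urea–H2O2 (1.2 equiv), BF3·OEt2, CH2Cl2, −20 to 0 °C; then Et3SiH, −40 to 0 °C
Reagents that add atoms: hydrogen peroxide (OO), used as its urea adduct
Why: BF3 ionises the tertiary, doubly benzylic alcohol, hydrogen peroxide captures the cation as hydroperoxide 11, and Lewis-acid activation of the O–O bond triggers a Hock (Criegee-type) 1,2-shift of the fused aryl carbon from carbon to oxygen, giving the 2-aryl-chromenylium (oxocarbenium) ion 12, which triethylsilane then reduces. The closest known reactions are the cumene-type Hock rearrangement, the acid-induced ring expansion of 1-indanyl hydroperoxide to 2-hydroxychroman, and the Et3SiH/BF3 reduction of aryl-substituted cyclic oxocarbenium ions used for C-aryl glycosides. No new cyclisation closes the six-membered ring: the five-membered carbocycle is expanded by one atom through carbon-to-oxygen aryl migration, O1 entering between the former C3a and C3 of the indane. The new stereocentre C2 should be set by hydride delivery to the convex face of the cis-fused bicyclic cation, anti to the pseudoaxial C3–O bond that allylic strain with the coplanar 2-aryl group enforces, so that the aryl group ends cis to both carbonate oxygens (2R). The step needs migration of the fused aryl group in preference to the pendant aryl group and to the oxygenated C2 of the indane: the ortho-benzyloxy group makes the fused ring the best migrating group, the weakly donating acetoxy group retards the pendant ring, and the electron-poor carbonate retards alkyl migration and later ionisation at C4.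

Step 8
Reactants: 14 1-(2,3,4-trihydroxyphenyl)ethan-1-one
Product: 15 1-[3,4-bis(benzyloxy)-2-hydroxyphenyl]ethan-1-one
Conditions: BnBr (2.1 equiv), K2CO3, acetone, reflux
Reagents that add atoms: benzyl bromide (BrCc1ccccc1)
Why: Williamson etherification should spare the 2-OH, which is hydrogen-bonded to the carbonyl group.

Step 9
Reactants: 15 1-[3,4-bis(benzyloxy)-2-hydroxyphenyl]ethan-1-one
Product: 16 1-[3,4-bis(benzyloxy)-2-(methoxymethoxy)phenyl]ethan-1-one
Conditions: NaH, MOMCl, DMF, 0 °C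
Reagents that add atoms: chloromethyl methyl ether (COCCl)
Why: O-alkylation of the sodium phenoxide gives the acetal ether that base-mediated epoxidation requires.

Step 10
Reactants: 16 1-[3,4-bis(benzyloxy)-2-(methoxymethoxy)phenyl]ethan-1-one; 17 4-(benzyloxy)benzaldehyde
Product: 18 (E)-1-[3,4-bis(benzyloxy)-2-(methoxymethoxy)phenyl]-3-[4-(benzyloxy)phenyl]prop-2-en-1-one
Conditions: KOH, EtOH/THF, rt
Reagents that add atoms: none
Why: Claisen–Schmidt condensation should give the (E)-chalcone.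

Step 11
Reactants: 18 (E)-1-[3,4-bis(benzyloxy)-2-(methoxymethoxy)phenyl]-3-[4-(benzyloxy)phenyl]prop-2-en-1-one
Product: 19 [(2S,3R)-3-[4-(benzyloxy)phenyl]oxiran-2-yl][3,4-bis(benzyloxy)-2-(methoxymethoxy)phenyl]methanone
Conditions: poly-D-leucine, urea–H2O2, DBU, THF, rt
Reagents that add atoms: hydrogen peroxide (OO), used as its urea adduct
Why: Juliá–Colonna epoxidation with the D-configured polypeptide should give the (2S,3R)-epoxide, whose α-carbon becomes C3 of the upper unit.

Step 12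
Reactants: 19 [(2S,3R)-3-[4-(benzyloxy)phenyl]oxiran-2-yl][3,4-bis(benzyloxy)-2-(methoxymethoxy)phenyl]methanone
Product: 20 (2S,3S)-7,8-bis(benzyloxy)-2-[4-(benzyloxy)phenyl]-3-hydroxychroman-4-one
Conditions: conc. HCl, MeOH/THF, 50 °C
Reagents that add atoms: none
Why: Acidic removal of the methoxymethyl group and 6-endo opening of the epoxide at the benzylic carbon by the phenol should give the trans-dihydroflavonol, the α-C–O bond being retained and C2 taking the favoured trans arrangement.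

Step 13
Reactants: 20 (2S,3S)-7,8-bis(benzyloxy)-2-[4-(benzyloxy)phenyl]-3-hydroxychroman-4-one
Product: 21 (2S,3R,4S)-7,8-bis(benzyloxy)-2-[4-(benzyloxy)phenyl]chroman-3,4-diol
Conditions: NaBH4, EtOH/THF, 0 °C
Reagents that add atoms: none
Why: Hydride reduction of a trans-dihydroflavonol should give the 3,4-trans diol by axial attack; the C4 configuration is lost in the next step in any case.

Step 14
Reactants: 21 (2S,3R,4S)-7,8-bis(benzyloxy)-2-[4-(benzyloxy)phenyl]chroman-3,4-diol; 13 4-[(2R,3S,4R)-7,8-bis(benzyloxy)-3,4-(carbonyldioxy)chroman-2-yl]phenyl acetate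
Product: 22 protected dimer: 13 bearing at C6 the 7,8-bis(benzyloxy)-2-[4-(benzyloxy)phenyl]-3-hydroxychroman-4-yl group (all stereocentres as in 24)
Conditions: BF3·OEt2, CH2Cl2, −20 to 0 °C; 13 in excess (3 equiv, recovered), slow addition of 21
Reagents that add atoms: none
Why: Lewis-acid ionisation of the benzylic 4-OH gives a cation stabilised by O1 and the 7-benzyloxy group, and Friedel–Crafts alkylation at C6 of 13 (para to O1, ortho to 7-O) anti to the 3-OH should give the 3,4-trans interflavan bond, as in proanthocyanidin couplings.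

Step 15
Reactants: 22 protected dimer
Product: 23 penta-O-benzyl ether of 24 (benzyl groups on the four 7,8-oxygens and on the 4'-oxygen of the upper unit)
Conditions: K2CO3, MeOH/THF, 0 °C to rt; AcOH quench
Reagents that add atoms: none
Why: Mild methanolysis should cleave the aryl acetate and the cyclic carbonate without touching the benzyl ethers or the stereocentres.

Step 16
Reactants: 23 penta-O-benzyl ether of 24
Product: 24 (2R,3R,4R)-2-(4-hydroxyphenyl)-6-[(2S,3R,4S)-3,7,8-trihydroxy-2-(4-hydroxyphenyl)chroman-4-yl]chroman-3,4,7,8-tetrol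
Conditions: H2 (1 atm), Pd(OH)2/C, THF/MeOH, rt
Reagents that add atoms: none
Why: Hydrogenolysis of the five aryl benzyl ethers under neutral conditions should release the polyphenol.

**Compound list**

1 | 2,3-bis(benzyloxy)benzaldehyde | O=Cc1cccc(OCc2ccccc2)c1OCc1ccccc1 | starting material
2 | tert-butyl (triphenylphosphoranylidene)acetate | CC(C)(C)OC(=O)C=P(c1ccccc1)(c1ccccc1)c1ccccc1 | starting material
3 | tert-butyl (E)-3-[2,3-bis(benzyloxy)phenyl]prop-2-enoate | CC(C)(C)OC(=O)/C=C/c1cccc(OCc2ccccc2)c1OCc1ccccc1 | intermediate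
4 | 4-iodophenyl acetate | CC(=O)Oc1ccc(I)cc1 | starting material
5 | tert-butyl (Z)-3-(4-acetoxyphenyl)-3-[2,3-bis(benzyloxy)phenyl]prop-2-enoate | CC(C)(C)OC(=O)/C=C(\c1cccc(OCc2ccccc2)c1OCc1ccccc1)c1ccc(OC(C)=O)cc1 | intermediate
6 | 4-[4,5-bis(benzyloxy)-1-oxo-1H-inden-3-yl]phenyl acetate | O=C1C=C(c3ccc(OC(C)=O)cc3)c2c1ccc(OCc1ccccc1)c2OCc1ccccc1 | intermediate
7 | 4-[(1S)-4,5-bis(benzyloxy)-1-hydroxy-1H-inden-3-yl]phenyl acetate | O[C@H]1C=C(c3ccc(OC(C)=O)cc3)c2c1ccc(OCc1ccccc1)c2OCc1ccccc1 | intermediate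
8 | 4-[(1R,2R,3S)-4,5-bis(benzyloxy)-2,3-epoxy-1-hydroxyindan-3-yl]phenyl acetate (epoxide cis to 1-OH) | O[C@H]1[C@H]3O[C@@]3(c3ccc(OC(C)=O)cc3)c2c1ccc(OCc1ccccc1)c2OCc1ccccc1 | intermediate
9 | 4-[(1R,2R)-4,5-bis(benzyloxy)-1,2,3-trihydroxyindan-3-yl]phenyl acetate (C3 epimers) | O[C@H]1[C@@H](O)C(O)(c3ccc(OC(C)=O)cc3)c2c1ccc(OCc1ccccc1)c2OCc1ccccc1 | intermediate
10 | 4-[(1R,2R)-4,5-bis(benzyloxy)-1,2-(carbonyldioxy)-3-hydroxyindan-3-yl]phenyl acetate | O5[C@H]1[C@@H](OC5=O)C(O)(c3ccc(OC(C)=O)cc3)c2c1ccc(OCc1ccccc1)c2OCc1ccccc1 | intermediate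
11 | 4-[(1R,2R)-4,5-bis(benzyloxy)-1,2-(carbonyldioxy)-3-hydroperoxyindan-3-yl]phenyl acetate | O5[C@H]1[C@@H](OC5=O)C(OO)(c3ccc(OC(C)=O)cc3)c2c1ccc(OCc1ccccc1)c2OCc1ccccc1 | intermediate
12 | 2-(4-acetoxyphenyl)-7,8-bis(benzyloxy)-3,4-cis-(carbonyldioxy)-3,4-dihydrochromenylium ion | CC(=O)Oc1ccc(cc1)C2=[O+]c3c(ccc(OCc4ccccc4)c3OCc3ccccc3)[C@@H](O5)[C@H]2OC5=O | intermediate
13 | 4-[(2R,3S,4R)-7,8-bis(benzyloxy)-3,4-(carbonyldioxy)chroman-2-yl]phenyl acetate | CC(=O)Oc1ccc(cc1)[C@H]2Oc3c(ccc(OCc4ccccc4)c3OCc3ccccc3)[C@@H](O5)[C@H]2OC5=O | intermediate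
14 | 1-(2,3,4-trihydroxyphenyl)ethan-1-one | CC(=O)c1ccc(O)c(O)c1O | starting material
15 | 1-[3,4-bis(benzyloxy)-2-hydroxyphenyl]ethan-1-one | CC(=O)c1ccc(OCc2ccccc2)c(OCc2ccccc2)c1O | intermediate
16 | 1-[3,4-bis(benzyloxy)-2-(methoxymethoxy)phenyl]ethan-1-one | CC(=O)c1ccc(OCc2ccccc2)c(OCc2ccccc2)c1OCOC | intermediate
17 | 4-(benzyloxy)benzaldehyde | O=Cc1ccc(OCc2ccccc2)cc1 | starting material
18 | (E)-1-[3,4-bis(benzyloxy)-2-(methoxymethoxy)phenyl]-3-[4-(benzyloxy)phenyl]prop-2-en-1-one | COCOc1c(C(=O)/C=C/c2ccc(OCc3ccccc3)cc2)ccc(OCc2ccccc2)c1OCc1ccccc1 | intermediate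
19 | [(2S,3R)-3-[4-(benzyloxy)phenyl]oxiran-2-yl][3,4-bis(benzyloxy)-2-(methoxymethoxy)phenyl]methanone | COCOc1c(C(=O)[C@H]2O[C@@H]2c2ccc(OCc3ccccc3)cc2)ccc(OCc2ccccc2)c1OCc1ccccc1 | intermediate
20 | (2S,3S)-7,8-bis(benzyloxy)-2-[4-(benzyloxy)phenyl]-3-hydroxychroman-4-one | O=C1c2ccc(OCc3ccccc3)c(OCc3ccccc3)c2O[C@@H](c2ccc(OCc3ccccc3)cc2)[C@@H]1O | intermediate
21 | (2S,3R,4S)-7,8-bis(benzyloxy)-2-[4-(benzyloxy)phenyl]chroman-3,4-diol | O[C@H]1c2ccc(OCc3ccccc3)c(OCc3ccccc3)c2O[C@@H](c2ccc(OCc3ccccc3)cc2)[C@@H]1O | intermediate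
22 | protected dimer (4'-O-acetyl, 3,4-O-carbonyl, penta-O-benzyl derivative of 24) | CC(=O)Oc1ccc(cc1)[C@H]2Oc3c(cc([C@H]4c6ccc(OCc7ccccc7)c(OCc7ccccc7)c6O[C@@H](c6ccc(OCc7ccccc7)cc6)[C@@H]4O)c(OCc4ccccc4)c3OCc3ccccc3)[C@@H](O5)[C@H]2OC5=O | intermediate
23 | penta-O-benzyl ether of 24 | Oc1ccc(cc1)[C@H]2Oc3c(cc([C@H]4c6ccc(OCc7ccccc7)c(OCc7ccccc7)c6O[C@@H](c6ccc(OCc7ccccc7)cc6)[C@@H]4O)c(OCc4ccccc4)c3OCc3ccccc3)[C@@H](O)[C@H]2O | intermediate
24 | (2R,3R,4R)-2-(4-hydroxyphenyl)-6-[(2S,3R,4S)-3,7,8-trihydroxy-2-(4-hydroxyphenyl)chroman-4-yl]chroman-3,4,7,8-tetrol | Oc1ccc([C@H]2Oc3c(cc([C@H]4c5ccc(O)c(O)c5O[C@@H](c5ccc(O)cc5)[C@@H]4O)c(O)c3O)[C@@H](O)[C@H]2O)cc1 | target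

**Step count.** Total: 16 steps. Longest linear sequence: 10 steps (steps 1–7, then 14–16).

**Steps most likely to fail**

Step 7. A group other than the fused aryl carbon may migrate to oxygen, or hydride may be delivered to the wrong face of the cyclic cation (or the ring-opened ketone may be over-reduced). The fallback sets out from 10 and comes back at 13. The peroxide/BF3·OEt2 stage is run without silane and quenched with water, which should give the ring-opened hydroxy ketone 4-{[(4R,5R)-5-[3,4-bis(benzyloxy)-2-hydroxyphenyl]-2-oxo-1,3-dioxolan-4-yl]carbonyl}phenyl acetate F1. Reagent-controlled reduction with (S)-2-methyl-CBS-oxazaborolidine and BH3·SMe2 should give the (S)-configured benzylic alcohol F2. Intramolecular Mitsunobu etherification (PPh3, diisopropyl azodicarboxylate, THF, 0 °C) by the phenol, with inversion at the benzylic carbon, then closes the pyran ring to 13. C2 is thus set by the catalyst and an SN2 step rather than by the facial bias of the cation.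

Step 14. The cation from 21 may be captured by the electron-rich A ring of a second molecule of 21 (self-condensation), or attack may occur at C5 of 13 rather than C6. The fallback sets out from 21 and comes back at 24. Bromination with N-bromosuccinimide (CH2Cl2, −20 °C) at the most activated position should give (2S,3R,4S)-7,8-bis(benzyloxy)-2-[4-(benzyloxy)phenyl]-6-bromochroman-3,4-diol F3, whose A ring can no longer act as a nucleophile. BF3·OEt2-mediated coupling with a small excess of 13 gives the 6-bromo protected dimer F4, K2CO3/MeOH gives the 6-bromo penta-O-benzyl dimer F5, and hydrogenolysis (H2, Pd(OH)2/C, Et3N) removes the bromine together with the benzyl groups to give 24.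

Step 5. The benzylic cation formed on epoxide opening may undergo a 1,2-hydride shift (semipinacol rearrangement to an indan-2-one) instead of hydration, or the allylic alcohol may be oxidised back to the enone. The fallback sets out from 7 and comes back at 9. Hydrogen-bond-directed syn dihydroxylation with stoichiometric OsO4 and N,N,N',N'-tetramethylethylenediamine (CH2Cl2, −78 °C) avoids any cation and proceeds through the chelated osmate ester (hexavalent osmium) F6. Cleavage with aqueous Na2SO3 gives 9 as its single all-cis C3 epimer.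

**Further compounds**

F1 | step 7 | 4-{[(4R,5R)-5-[3,4-bis(benzyloxy)-2-hydroxyphenyl]-2-oxo-1,3-dioxolan-4-yl]carbonyl}phenyl acetate (cis-disubstituted carbonate) | CC(=O)Oc1ccc(cc1)C(=O)[C@@H]2OC(=O)O[C@@H]2c1ccc(OCc3ccccc3)c(OCc3ccccc3)c1O
F2 | step 7 | 4-{(S)-[(4S,5R)-5-[3,4-bis(benzyloxy)-2-hydroxyphenyl]-2-oxo-1,3-dioxolan-4-yl](hydroxy)methyl}phenyl acetate | CC(=O)Oc1ccc(cc1)[C@H](O)[C@@H]2OC(=O)O[C@@H]2c1ccc(OCc3ccccc3)c(OCc3ccccc3)c1O
F3 | step 14 | (2S,3R,4S)-7,8-bis(benzyloxy)-2-[4-(benzyloxy)phenyl]-6-bromochroman-3,4-diol | O[C@H]1c2cc(Br)c(OCc3ccccc3)c(OCc3ccccc3)c2O[C@@H](c2ccc(OCc3ccccc3)cc2)[C@@H]1O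
F4 | step 14 | 6-bromo (upper unit) analogue of protected dimer 22 | CC(=O)Oc1ccc(cc1)[C@H]2Oc3c(cc([C@H]4c6cc(Br)c(OCc7ccccc7)c(OCc7ccccc7)c6O[C@@H](c6ccc(OCc7ccccc7)cc6)[C@@H]4O)c(OCc4ccccc4)c3OCc3ccccc3)[C@@H](O5)[C@H]2OC5=O
F5 | step 14 | 6-bromo (upper unit) analogue of 23 | Oc1ccc(cc1)[C@H]2Oc3c(cc([C@H]4c6cc(Br)c(OCc7ccccc7)c(OCc7ccccc7)c6O[C@@H](c6ccc(OCc7ccccc7)cc6)[C@@H]4O)c(OCc4ccccc4)c3OCc3ccccc3)[C@@H](O)[C@H]2O
F6 | step 5 | cyclic 2,3-osmate ester of the all-cis triol, chelated by N,N,N',N'-tetramethylethylenediamine | O[C@H]1[C@H]2O[Os-2]3(=O)(=O)([N+](C)(C)CC[N+]3(C)C)O[C@@]2(c2ccc(OC(C)=O)cc2)c2c1ccc(OCc1ccccc1)c2OCc1ccccc1
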